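Numbering: C1≡C2–C3=C4–C5–C6(Cl)–C7(OAc)–C8, ring O/C9–C13, ethyl C14–C15. Retrosynthetic cuts in order: C1–H back to C1–SiMe3; C12–Br and C10–Cl back to the enone C10=C11–C12=O; C9–H back to a hemiketal; then the ring bond O–C9, which unfolds the oxane into a furan.
Enabling feature: the 2,6-cis oxane (O, C9–C13) has halogens on C10 and C12 flanking C11H2 and carbon arms on C9 and C13. This is the pattern left when a 5-alkyl-2-(1-hydroxypropyl)furan (furan carbons = C9–C12, carbinol = C13) is oxidatively ring-expanded.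
Remaining cuts: C8–C9 (5-furyl anion + terminal epoxide), C7–C8 (C1 carbenoid + α-chloro aldehyde), C5–C6 ([3,3] shift), C2–C3 (acetylide + acrolein).
Forward order: the C1–C8 enyne chloro-epoxide and the C9–C15 furyl carbinol are made separately and joined at C8–C9. Only then is the single ring closed, and it is kept to the end.
Stereochemistry: E-alkene from the chair Claisen transition state; C6 from catalyst-controlled α-chlorination; C7 by 1,2-induction from C6; C13 from asymmetric transfer hydrogenation. C9, C10 and C12 are relayed from C13 inside the ring (hydride anti to ethyl, axial chloride, equatorial hydride then SN2 inversion).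
Key step: step 11

Remark: in step 4 the antipode of the amine catalyst that gives the 2R aldehyde is used. Its sense of induction is checked by reducing a sample of the product to the chlorohydrin and correlating it before scale-up.

Step 1
Reactants: 1 ethynyltrimethylsilane; 2 acrolein
Product: 4 rac-5-(trimethylsilyl)pent-1-en-4-yn-3-ol, via lithium (trimethylsilyl)acetylide 3 (not isolated)
Conditions: n-BuLi, THF, −78 °C; then 2, −78 °C; aq NH4Cl
Reagents that add atoms: none
Why: Acetylide addition to an aldehyde: the hard lithium acetylide attacks the enal carbonyl in the 1,2-mode and forms C2–C3, and the carbinol centre may stay racemic because the next step destroys it.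

Step 2
Reactants: 4 rac-5-(trimethylsilyl)pent-1-en-4-yn-3-ol; 5 triethyl orthoacetate
Product: 7 ethyl (4E)-7-(trimethylsilyl)hept-4-en-6-ynoate, via mixed ketene acetal 6 (not isolated)
Conditions: EtCO2H (cat.), 5 (excess, neat), 140 °C, EtOH distilled off
Reagents that add atoms: none
Why: Johnson–Claisen rearrangement: acid-catalysed exchange gives the ketene acetal, whose chair-like [3,3] shift through the vinyl group (easier than the shift through the silylated alkyne) holds the alkynyl group pseudo-equatorial and so forms C5–C6 and the E C3=C4 alkene while adding C6 and C7.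

Step 3
Reactants: 7 ethyl (4E)-7-(trimethylsilyl)hept-4-en-6-ynoate
Product: 8 (4E)-7-(trimethylsilyl)hept-4-en-6-ynal
Conditions: i-Bu2AlH, CH2Cl2, −78 °C; aq potassium sodium tartrate
Reagents that add atoms: none
Why: Partial ester reduction: at −78 °C the aluminium hemiacetal persists and releases the aldehyde only on work-up, and the silylated enyne is not hydroaluminated at this temperature.

Step 4
Reactants: 8 (4E)-7-(trimethylsilyl)hept-4-en-6-ynal
Product: 9 (2R,4E)-2-chloro-7-(trimethylsilyl)hept-4-en-6-ynal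
Conditions: NCS, trans-2,5-diphenylpyrrolidine (10 mol %, antipode giving 2R), CH2Cl2, 0 °C to rt; pentane, filtration, used crude
Reagents that add atoms: N-chlorosuccinimide, O=C1CCC(=O)N1Cl
Why: Enamine-catalysed asymmetric α-chlorination of a linear aldehyde: the C2-symmetric amine leaves one enamine face open to chlorine transfer and thereby sets C6 as R, and the configurationally labile product is only filtered and carried on at once.

Step 5
Reactants: 9 (2R,4E)-2-chloro-7-(trimethylsilyl)hept-4-en-6-ynal; 10 chloroiodomethane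
Product: 13 (2S)-2-[(1R,3E)-1-chloro-6-(trimethylsilyl)hex-3-en-5-yn-1-yl]oxirane, via chloromethyllithium 11 (not isolated), via lithium dichloroalkoxide 12 (not isolated)
Conditions: MeLi·LiBr added to 9 + 10, THF/Et2O, −78 °C; then rt
Reagents that add atoms: none
Why: Halomethyllithium homologation of an aldehyde to a terminal epoxide: iodine–lithium exchange outruns addition of MeLi, the carbenoid attacks through a Cornforth-type transition state (C=O and C6–Cl dipoles opposed) to give the 6,7-anti alkoxide (7S), and on warming the alkoxide displaces the primary C8 chloride in preference to the secondary C6 chloride, any minor diastereomer being removed on silica.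

Step 6
Reactants: 14 1-(furan-2-yl)propan-1-one
Product: 15 (1S)-1-(furan-2-yl)propan-1-ol
Conditions: RuCl(p-cymene)[(S,S)-TsDPEN] (0.5 mol %), HCO2H/Et3N (5:2), rt
Reagents that add atoms: none
Why: Noyori asymmetric transfer hydrogenation of a heteroaryl alkyl ketone: the (S,S)-configured ruthenium hydride selects the ketone face through the CH–π contact between the cymene ligand and the furan and gives the (S)-carbinol, the future C13.

Step 7
Reactants: 15 (1S)-1-(furan-2-yl)propan-1-ol
Product: 16 triethyl{[(1S)-1-(furan-2-yl)propyl]oxy}silane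
Conditions: Et3SiCl, imidazole, CH2Cl2, 0 °C
Reagents that add atoms: chlorotriethylsilane, CC[Si](Cl)(CC)CC
Why: Standard silylation of a secondary alcohol, with a group that survives n-BuLi yet can later be removed by weak acid without touching the alkynylsilane or an acetate.

Step 8
Reactants: 16 triethyl{[(1S)-1-(furan-2-yl)propyl]oxy}silane; 13 (2S)-2-[(1R,3E)-1-chloro-6-(trimethylsilyl)hex-3-en-5-yn-1-yl]oxirane
Product: 18 (2S,3R,5E)-3-chloro-1-{5-[(1S)-1-(triethylsilyloxy)propyl]furan-2-yl}-8-(trimethylsilyl)oct-5-en-7-yn-2-ol, via 5-lithiofuran 17 (not isolated)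
Conditions: 16 (1.5 equiv), n-BuLi, THF, 0 °C; then 13, BF3·OEt2, −78 °C; H2O
Reagents that add atoms: none
Why: α-Lithiation of a 2-substituted furan followed by BF3-assisted SN2 opening of a terminal epoxide by the organolithium at its CH2 end forms C8–C9 without touching C7, and the boron-bound alkoxide formed at −78 °C cannot displace the neighbouring C6 chloride.

Step 9
Reactants: 18 (2S,3R,5E)-3-chloro-1-{5-[(1S)-1-(triethylsilyloxy)propyl]furan-2-yl}-8-(trimethylsilyl)oct-5-en-7-yn-2-ol
Product: 19 (2S,3R,5E)-3-chloro-1-{5-[(1S)-1-(triethylsilyloxy)propyl]furan-2-yl}-8-(trimethylsilyl)oct-5-en-7-yn-2-yl acetate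
Conditions: Ac2O, pyridine, DMAP (cat.), CH2Cl2, 0 °C to rt
Reagents that add atoms: acetic anhydride, CC(=O)OC(C)=O
Why: DMAP-catalysed acylation of the only free hydroxyl installs the acetate of the target early, and the weak amine base does not close the chlorohydrin to an epoxide.

Step 10
Reactants: 19 (2S,3R,5E)-3-chloro-1-{5-[(1S)-1-(triethylsilyloxy)propyl]furan-2-yl}-8-(trimethylsilyl)oct-5-en-7-yn-2-yl acetate
Product: 20 (2S,3R,5E)-3-chloro-1-{5-[(1S)-1-hydroxypropyl]furan-2-yl}-8-(trimethylsilyl)oct-5-en-7-yn-2-yl acetate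
Conditions: AcOH/THF/H2O (3:1:1), rt
Reagents that add atoms: none
Why: Weak-acid hydrolysis of a triethylsilyl ether is faster than cleavage of the C(sp)–Si bond or the acetate, and acetic acid is too weak to ionise the furfuryl C13–O bond, so C13 stays S.

Step 11
Reactants: 20 (2S,3R,5E)-3-chloro-1-{5-[(1S)-1-hydroxypropyl]furan-2-yl}-8-(trimethylsilyl)oct-5-en-7-yn-2-yl acetate
Product: 22 (2S,3R,5E)-3-chloro-1-[(6S)-6-ethyl-2-hydroxy-5-oxo-5,6-dihydro-2H-pyran-2-yl]-8-(trimethylsilyl)oct-5-en-7-yn-2-yl acetate (C9 epimers), via (Z)-ene-dione 21 (not isolated)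
Conditions: NBS (1.05 equiv), NaHCO3, THF/H2O (4:1), 0 °C
Reagents that add atoms: water, O
Why: Achmatowicz rearrangement of a 2-furyl carbinol, here on a 2,5-disubstituted furan: bromonium transfer from NBS to one furan α-carbon and capture by water at the other give a 2,5-dihydrofuran adduct that loses HBr and opens to the (Z)-ene-dione 21, with ketones at C9 and C12 and the C10=C11 alkene between them. The C13 hydroxyl then adds to the C9 carbonyl, which forms the O–C9 bond and closes the only ring of the target, the six-membered pyranone, in a 6-exo-trig hemiketalisation made possible by the Z geometry inherited from the furan. C9 is the only new stereocentre; it equilibrates through 21 and settles under anomeric control (hydroxyl axial), its configuration is irrelevant because step 12 planarises it, and C13 stays S because none of its bonds is broken. The step needs chemoselectivity for the furan over the C3=C4–C1≡C2 enyne, and the substrate secures it because a 2,5-dialkylfuran is far more nucleophilic than an alkene conjugated to a silyl-capped alkyne, so one equivalent of NBS at 0 °C is consumed by the furan alone. The C7 oxygen is masked as the acetate so that only the C13 hydroxyl can cyclise, and NaHCO3 takes up the HBr so that the acetate, the C6 chloride and the C–Si bond are left alone.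

Step 12
Reactants: 22 (2S,3R,5E)-3-chloro-1-[(6S)-6-ethyl-2-hydroxy-5-oxo-5,6-dihydro-2H-pyran-2-yl]-8-(trimethylsilyl)oct-5-en-7-yn-2-yl acetate
Product: 24 (2S,3R,5E)-3-chloro-1-[(2R,6S)-6-ethyl-5-oxo-5,6-dihydro-2H-pyran-2-yl]-8-(trimethylsilyl)oct-5-en-7-yn-2-yl acetate, via oxocarbenium trifluoroacetate 23 (not isolated)
Conditions: Et3SiH, CF3CO2H, CH2Cl2, −40 to 0 °C
Reagents that add atoms: none
Why: Silane–acid ionic reduction of an Achmatowicz hemiketal: acid ionises C9–OH to the flattened oxocarbenium ion and Et3SiH delivers hydride axially to C9 from the face opposite the C13 ethyl group, so the two carbon arms end cis (9R) while enone, acetate and enyne are inert to the silane.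

Step 13
Reactants: 24 (2S,3R,5E)-3-chloro-1-[(2R,6S)-6-ethyl-5-oxo-5,6-dihydro-2H-pyran-2-yl]-8-(trimethylsilyl)oct-5-en-7-yn-2-yl acetate
Product: 25 (2S,3R,5E)-3-chloro-1-[(2R,3R,6S)-3-chloro-6-ethyl-5-oxooxan-2-yl]-8-(trimethylsilyl)oct-5-en-7-yn-2-yl acetate
Conditions: HCl (2 M in Et2O, excess), CH2Cl2, −40 to −10 °C; volatiles removed cold, used crude at once
Reagents that add atoms: hydrogen chloride, Cl
Why: Hydrochlorination (conjugate addition of HCl) of a cyclic enone: in the half-chair with both arms pseudo-equatorial the small chloride adds to C10 of the protonated enone on the staggered axial path anti to the pseudo-axial C9–H, which gives the axial 10R chloride cis to the C8 arm, and this site has no syn-axial hydrogen (its 1,3-partners are the ring oxygen and the C12 carbonyl), so reversibility should not work against it.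

Step 14
Reactants: 25 (2S,3R,5E)-3-chloro-1-[(2R,3R,6S)-3-chloro-6-ethyl-5-oxooxan-2-yl]-8-(trimethylsilyl)oct-5-en-7-yn-2-yl acetate
Product: 26 (2S,3R,5E)-3-chloro-1-[(2R,3R,5S,6S)-3-chloro-6-ethyl-5-hydroxyoxan-2-yl]-8-(trimethylsilyl)oct-5-en-7-yn-2-yl acetate
Conditions: LiBH(s-Bu)3, THF, −78 °C; pH 7 phosphate buffer, H2O2, 0 °C
Reagents that add atoms: none
Why: Bulky trialkylborohydride reduction of a six-ring ketone: equatorial attack, reinforced because the axial path is blocked by the axial C10 chloride, gives the axial 12S alcohol, the low temperature lets reduction outrun enolisation and loss of HCl, the ester is not reduced, and the neutral oxidative work-up spares acetate and alkynylsilane.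

Step 15
Reactants: 26 (2S,3R,5E)-3-chloro-1-[(2R,3R,5S,6S)-3-chloro-6-ethyl-5-hydroxyoxan-2-yl]-8-(trimethylsilyl)oct-5-en-7-yn-2-yl acetate
Product: 27 (2S,3R,5E)-1-[(2R,3R,5R,6S)-5-bromo-3-chloro-6-ethyloxan-2-yl]-3-chloro-8-(trimethylsilyl)oct-5-en-7-yn-2-yl acetate
Conditions: CBr4, P(n-C8H17)3, toluene, 70 °C
Reagents that add atoms: carbon tetrabromide, BrC(Br)(Br)Br
Why: Appel-type bromination with a trialkylphosphine: bromide displaces the axial oxyphosphonium group from the equatorial side in an SN2 step that relieves the syn-diaxial O/Cl contact and gives the equatorial 12R bromide trans to the ethyl group, and the axial leaving group is not anti-periplanar to the C13–O ring bond, so the ring oxygen cannot participate.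

Step 16
Reactants: 27 (2S,3R,5E)-1-[(2R,3R,5R,6S)-5-bromo-3-chloro-6-ethyloxan-2-yl]-3-chloro-8-(trimethylsilyl)oct-5-en-7-yn-2-yl acetate
Product: 28 (2S,3R,5E)-1-[(2R,3R,5R,6S)-5-bromo-3-chloro-6-ethyloxan-2-yl]-3-chlorooct-5-en-7-yn-2-yl acetate
Conditions: n-Bu4NF, AcOH (1:1), THF, 0 °C
Reagents that add atoms: none
Why: Fluoride-induced protodesilylation of an alkynylsilane is fast at 0 °C, and the acetic acid buffer removes the basicity that could cleave the acetate or eliminate HBr or HCl.

Compound list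
1 | ethynyltrimethylsilane | C#C[Si](C)(C)C | starting material
2 | acrolein | C=CC=O | starting material
3 | lithium (trimethylsilyl)acetylide | [Li]C#C[Si](C)(C)C | intermediate
4 | rac-5-(trimethylsilyl)pent-1-en-4-yn-3-ol | C=CC(O)C#C[Si](C)(C)C | intermediate
5 | triethyl orthoacetate | CC(OCC)(OCC)OCC | starting material
6 | mixed ketene acetal, 3-[(1-ethoxyethenyl)oxy]-5-(trimethylsilyl)pent-1-en-4-yne | C=C(OCC)OC(C=C)C#C[Si](C)(C)C | intermediate
7 | ethyl (4E)-7-(trimethylsilyl)hept-4-en-6-ynoate | CCOC(=O)CC/C=C/C#C[Si](C)(C)C | intermediate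
8 | (4E)-7-(trimethylsilyl)hept-4-en-6-ynal | O=CCC/C=C/C#C[Si](C)(C)C | intermediate
9 | (2R,4E)-2-chloro-7-(trimethylsilyl)hept-4-en-6-ynal | C[Si](C)(C)C#C/C=C/C[C@@H](Cl)C=O | intermediate
10 | chloroiodomethane | ClCI | starting material
11 | chloromethyllithium | [Li]CCl | intermediate
12 | lithium (2S,3R,5E)-1,3-dichloro-8-(trimethylsilyl)oct-5-en-7-yn-2-olate | C[Si](C)(C)C#C/C=C/C[C@@H](Cl)[C@H](CCl)O[Li] | intermediate
13 | (2S)-2-[(1R,3E)-1-chloro-6-(trimethylsilyl)hex-3-en-5-yn-1-yl]oxirane | C[Si](C)(C)C#C/C=C/C[C@@H](Cl)[C@H]1OC1 | intermediate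
14 | 1-(furan-2-yl)propan-1-one | CCC(=O)c1ccco1 | starting material
15 | (1S)-1-(furan-2-yl)propan-1-ol | CC[C@H](O)c1ccco1 | intermediate
16 | triethyl{[(1S)-1-(furan-2-yl)propyl]oxy}silane | CC[Si](CC)(CC)O[C@@H](CC)c1ccco1 | intermediate
17 | {5-[(1S)-1-(triethylsilyloxy)propyl]furan-2-yl}lithium | CC[Si](CC)(CC)O[C@@H](CC)c1ccc([Li])o1 | intermediate
18 | (2S,3R,5E)-3-chloro-1-{5-[(1S)-1-(triethylsilyloxy)propyl]furan-2-yl}-8-(trimethylsilyl)oct-5-en-7-yn-2-ol | C[Si](C)(C)C#C/C=C/C[C@@H](Cl)[C@H](Cc1ccc(o1)[C@H](CC)O[Si](CC)(CC)CC)O | intermediate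
19 | (2S,3R,5E)-3-chloro-1-{5-[(1S)-1-(triethylsilyloxy)propyl]furan-2-yl}-8-(trimethylsilyl)oct-5-en-7-yn-2-yl acetate | C[Si](C)(C)C#C/C=C/C[C@@H](Cl)[C@H](Cc1ccc(o1)[C@H](CC)O[Si](CC)(CC)CC)OC(C)=O | intermediate
20 | (2S,3R,5E)-3-chloro-1-{5-[(1S)-1-hydroxypropyl]furan-2-yl}-8-(trimethylsilyl)oct-5-en-7-yn-2-yl acetate | C[Si](C)(C)C#C/C=C/C[C@@H](Cl)[C@H](Cc1ccc(o1)[C@H](CC)O)OC(C)=O | intermediate
21 | (3E,6R,7S,10Z,13S)-7-acetoxy-6-chloro-13-hydroxy-1-(trimethylsilyl)pentadeca-3,10-dien-1-yne-9,12-dione | C[Si](C)(C)C#C/C=C/C[C@@H](Cl)[C@H](CC(=O)/C=C\C(=O)[C@H](CC)O)OC(C)=O | intermediate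
22 | (2S,3R,5E)-3-chloro-1-[(6S)-6-ethyl-2-hydroxy-5-oxo-5,6-dihydro-2H-pyran-2-yl]-8-(trimethylsilyl)oct-5-en-7-yn-2-yl acetate, C9 epimers | C[Si](C)(C)C#C/C=C/C[C@@H](Cl)[C@H](CC1(O)O[C@@H](CC)C(=O)C=C1)OC(C)=O | intermediate
23 | C9 oxocarbenium ion of 22 (O=C9 cation, 13S) as its trifluoroacetate | C[Si](C)(C)C#C/C=C/C[C@@H](Cl)[C@H](CC1=[O+][C@@H](CC)C(=O)C=C1)OC(C)=O.[O-]C(=O)C(F)(F)F | intermediate
24 | (2S,3R,5E)-3-chloro-1-[(2R,6S)-6-ethyl-5-oxo-5,6-dihydro-2H-pyran-2-yl]-8-(trimethylsilyl)oct-5-en-7-yn-2-yl acetate | C[Si](C)(C)C#C/C=C/C[C@@H](Cl)[C@H](C[C@H]1O[C@@H](CC)C(=O)C=C1)OC(C)=O | intermediate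
25 | (2S,3R,5E)-3-chloro-1-[(2R,3R,6S)-3-chloro-6-ethyl-5-oxooxan-2-yl]-8-(trimethylsilyl)oct-5-en-7-yn-2-yl acetate | C[Si](C)(C)C#C/C=C/C[C@@H](Cl)[C@H](C[C@H]1O[C@@H](CC)C(=O)C[C@H]1Cl)OC(C)=O | intermediate
26 | (2S,3R,5E)-3-chloro-1-[(2R,3R,5S,6S)-3-chloro-6-ethyl-5-hydroxyoxan-2-yl]-8-(trimethylsilyl)oct-5-en-7-yn-2-yl acetate | C[Si](C)(C)C#C/C=C/C[C@@H](Cl)[C@H](C[C@H]1O[C@@H](CC)[C@@H](O)C[C@H]1Cl)OC(C)=O | intermediate
27 | (2S,3R,5E)-1-[(2R,3R,5R,6S)-5-bromo-3-chloro-6-ethyloxan-2-yl]-3-chloro-8-(trimethylsilyl)oct-5-en-7-yn-2-yl acetate | C[Si](C)(C)C#C/C=C/C[C@@H](Cl)[C@H](C[C@H]1O[C@@H](CC)[C@H](Br)C[C@H]1Cl)OC(C)=O | intermediate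
28 | (2S,3R,5E)-1-[(2R,3R,5R,6S)-5-bromo-3-chloro-6-ethyloxan-2-yl]-3-chlorooct-5-en-7-yn-2-yl acetate (CNP0194255.2) | C#C/C=C/C[C@@H](Cl)[C@H](C[C@H]1O[C@@H](CC)[C@H](Br)C[C@H]1Cl)OC(C)=O | target

Total step count: 16.
Longest linear sequence: 14 steps (steps 1–5, then 8–16); the furan branch (steps 6 and 7) is made in parallel.

Steps most likely to fail

1. Step 13.
- **Risk:** The addition of HCl is reversible, so chloride may be lost again on concentration or under the basic hydride of step 14. The facial preference of a small nucleophile next to the C8 arm may also be weak.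
- **Fallback:** It leaves the route at 24 and rejoins it at 27. It never passes through a β-chloro ketone, and it installs the C10 chloride last by SN2 inversion of an alcohol.
- Copper-catalysed conjugate borylation of 24 (B2pin2, CuCl, NaOt-Bu, DPEphos, MeOH, THF, rt) would give the β-boryl ketone F1. The bulky boryl-copper species should approach C10 anti to the C8 arm, as cuprates do with 4-substituted cyclohexenones, and the enone should react well before the silyl-capped enyne.
- Oxidation with NaBO3·4H2O (retention at carbon) would give the equatorial β-hydroxy ketone F2.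
- Silylation (Et3SiCl, imidazole) would give the C10 triethylsilyl ether F3.
- LiBH(s-Bu)3 at −78 °C would give the axial C12 alcohol F4.
- CBr4 and P(n-C8H17)3 in toluene would give the equatorial C12 bromide F5.
- AcOH/THF/H2O would then free the equatorial C10 alcohol F6.
- CCl4 and P(n-C8H17)3 in warm toluene would replace that hydroxyl with inversion and give the axial chloride of 27.

2. Step 15.
- **Risk:** The axial oxyphosphonium group has anti-periplanar hydrogens on C11 and C13, so E2 elimination at 70 °C may compete with a displacement that is slowed by the neighbouring ethyl-bearing carbon.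
- **Fallback:** It runs from 26 to 27 and separates activation from displacement, so that the substitution can be run cold.
- Tf2O and 2,6-lutidine in CH2Cl2 at −78 °C would give the axial C12 triflate F7.
- F7 would then be treated with n-Bu4NBr in toluene at or below 0 °C. The far better leaving group allows SN2 inversion to the equatorial bromide without heating.

3. Step 5.
- **Risk:** The carbenoid may decompose before it adds. Such a small nucleophile may show poor facial selectivity. The aldehyde may epimerise under the basic conditions, and the alkoxide may close onto C6 instead of C8.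
- **Fallback:** It runs from 9 to 13 and replaces the carbenoid by a thermally stable, larger sulfur-stabilised carbanion.
- (Phenylsulfanyl)methyllithium (thioanisole, n-BuLi, DABCO, THF, then 9 at −78 °C) would give the anti β-hydroxy sulfide F8, which can be purified from its C7 epimer.
- S-Methylation with Me3OBF4 in CH2Cl2 would give the sulfonium tetrafluoroborate F9.
- NaH in THF at 0 °C would close the alkoxide onto C8 only, because the sulfonium group leaves far more readily than the secondary chloride. This returns epoxide 13.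

Further compounds
F1 | step 13 | (2S,3R,5E)-3-chloro-1-[(2R,3S,6S)-6-ethyl-5-oxo-3-(4,4,5,5-tetramethyl-1,3,2-dioxaborolan-2-yl)oxan-2-yl]-8-(trimethylsilyl)oct-5-en-7-yn-2-yl acetate | C[Si](C)(C)C#C/C=C/C[C@@H](Cl)[C@H](C[C@H]1O[C@@H](CC)C(=O)C[C@@H]1B2OC(C)(C)C(C)(C)O2)OC(C)=O
F2 | step 13 | (2S,3R,5E)-3-chloro-1-[(2R,3S,6S)-6-ethyl-3-hydroxy-5-oxooxan-2-yl]-8-(trimethylsilyl)oct-5-en-7-yn-2-yl acetate | C[Si](C)(C)C#C/C=C/C[C@@H](Cl)[C@H](C[C@H]1O[C@@H](CC)C(=O)C[C@@H]1O)OC(C)=O
F3 | step 13 | (2S,3R,5E)-3-chloro-1-[(2R,3S,6S)-6-ethyl-5-oxo-3-(triethylsilyloxy)oxan-2-yl]-8-(trimethylsilyl)oct-5-en-7-yn-2-yl acetate | C[Si](C)(C)C#C/C=C/C[C@@H](Cl)[C@H](C[C@H]1O[C@@H](CC)C(=O)C[C@@H]1O[Si](CC)(CC)CC)OC(C)=O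
F4 | step 13 | (2S,3R,5E)-3-chloro-1-[(2R,3S,5S,6S)-6-ethyl-5-hydroxy-3-(triethylsilyloxy)oxan-2-yl]-8-(trimethylsilyl)oct-5-en-7-yn-2-yl acetate | C[Si](C)(C)C#C/C=C/C[C@@H](Cl)[C@H](C[C@H]1O[C@@H](CC)[C@@H](O)C[C@@H]1O[Si](CC)(CC)CC)OC(C)=O
F5 | step 13 | (2S,3R,5E)-1-[(2R,3S,5R,6S)-5-bromo-6-ethyl-3-(triethylsilyloxy)oxan-2-yl]-3-chloro-8-(trimethylsilyl)oct-5-en-7-yn-2-yl acetate | C[Si](C)(C)C#C/C=C/C[C@@H](Cl)[C@H](C[C@H]1O[C@@H](CC)[C@H](Br)C[C@@H]1O[Si](CC)(CC)CC)OC(C)=O
F6 | step 13 | (2S,3R,5E)-1-[(2R,3S,5R,6S)-5-bromo-6-ethyl-3-hydroxyoxan-2-yl]-3-chloro-8-(trimethylsilyl)oct-5-en-7-yn-2-yl acetate | C[Si](C)(C)C#C/C=C/C[C@@H](Cl)[C@H](C[C@H]1O[C@@H](CC)[C@H](Br)C[C@@H]1O)OC(C)=O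
F7 | step 15 | (2S,3R,5E)-3-chloro-1-[(2R,3R,5S,6S)-3-chloro-6-ethyl-5-(trifluoromethylsulfonyloxy)oxan-2-yl]-8-(trimethylsilyl)oct-5-en-7-yn-2-yl acetate | C[Si](C)(C)C#C/C=C/C[C@@H](Cl)[C@H](C[C@H]1O[C@@H](CC)[C@@H](OS(=O)(=O)C(F)(F)F)C[C@H]1Cl)OC(C)=O
F8 | step 5 | (2S,3R,5E)-3-chloro-1-(phenylsulfanyl)-8-(trimethylsilyl)oct-5-en-7-yn-2-ol | C[Si](C)(C)C#C/C=C/C[C@@H](Cl)[C@H](CSc1ccccc1)O
F9 | step 5 | [(2S,3R,5E)-3-chloro-2-hydroxy-8-(trimethylsilyl)oct-5-en-7-yn-1-yl](methyl)(phenyl)sulfonium tetrafluoroborate | C[Si](C)(C)C#C/C=C/C[C@@H](Cl)[C@H](C[S+](C)c1ccccc1)O.F[B-](F)(F)F
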